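All runs come from a simulation with made-up constants, and the scatter is random.

4 questions came to me, and I treated them as one: how far apart the E and L peaks stand when X and G are kept equal.

in all of them: X 0.10 M; G 0.10 M
- alder: J 2 equiv; temperature 20 °C; run made earlier
- elm: J 3 equiv; temperature 31 °C; run made earlier
- north: J 4.00 equiv; temperature 35 °C; time 10 min
- north-west: J 4.00 equiv; temperature 15 °C; time 10 min
- south-east: J 4.00 equiv; at 35 °C until 2.0 min, from then on at 15 °C; time 10 min

| run | time / min | E / % | L / % | X / % |
|---|---|---|---|---|
| alder | 1.33 | 9.9 | 2.4 | 43.6 |
| alder | 3.00 | 14.9 | 3.9 | 41.0 |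
| alder | 6.00 | 19.2 | 3.9 | 37.7 |
| alder | 15.0 | 29.8 | 8.0 | 30.2 |
| elm | 0.667 | 13.4 | 3.7 | 40.2 |
| elm | 1.33 | 21.8 | 4.8 | 37.3 |
| elm | 3.00 | 33.2 | 8.5 | 30.5 |
| elm | 8.00 | 41.9 | 12.2 | 22.7 |

(standard deviation of a reading: 1 percentage point)

- J is single-handed; X and G are mirror images of each other, charged as a racemate, each of them at the stated concentration
- on the list of suspects stand: J + X -> E; J + G -> L; X <-> G; J <-> D; 2 J -> Z
- an excess is the difference of the two amounts in percent of their sum
- an excess is below zero if the other one leads
- the handed part of J does not stay in what it makes, so the products of the two hands are mirror images too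

- the flask that comes out highest in excess of E over L, or "all alike" when all lie within 1.5 percentage points (north / north-west / south-east / all alike)
- excess of E over L at the end, north
- excess of E over L at the end, north-west
- excess of E over L at the end, south-east

I ranked the events by time. The exchange X ⇌ G came first. At 1.33 min in alder, E had outrun L by 7.5 percentage points, yet G, taken by difference, stood 0.5 points from X, so the exchange was already keeping pace. Next came product formation: alder's opening pace corresponded to turning over the whole charge in 10.8 min. Last came the stall: between 6.00 min and 15.0 min the same reckoning gave 61.2 min, while X read 43.6% at the close of the opening stretch (1.33 min) and 30.2% at the close of the late one (15.0 min). With cX allowed for, cJ had dropped roughly 3.93-fold, so J was probably also leaving by D or Z.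

Since cJ multiplies the rates of both E and L, it cancels from their ratio, the selectivity factor. While cX equals cG at one temperature, every slice of product therefore carries the same excess. I carried the pooled excess, the summed E less the summed L over their total across both runs, which came to 59.0%. Single alder readings wandered from 57.7% to 66.2%, so I saw no temperature trend in these readings and reckoned 59.0% for each flask.

The forecast differed from my reckoning: it chose north-west, with north 56.5% (51% to 60%), north-west 60% (54% to 65%) and south-east 57.5% (52% to 61%). It added: “The ordering is only weakly supported.”

The result was all alike: north 58.7%, north-west 57.8%, south-east 58.6%, a spread of 0.90 points, with north-west lowest. Applied to north-west at 10.0 min, 59.0% turned its 30.5% of E into 7.86% of L; the flask held 8.15%.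

    J + X → E (k = 0.0540 /M/s, Ea = 64.0 kJ/mol)
    J + G → L (k = 0.0140 /M/s, Ea = 63.0 kJ/mol)
    X ⇌ G (k = 1.10 /s, Ea = 65.0 kJ/mol)
    J ⇌ D (K = 0.570, k = 0.0140 /s, Ea = 92.0 kJ/mol, ΔH = 8.00 kJ/mol)
    2 J → Z (k = 0.0270 /M/s, Ea = 47.0 kJ/mol)
    (constants at 35 °C)

A neighbour of north-west, charged with 2.40 equiv of J, held 23.3% of E at 10.0 min, so 59.0% gave 6.01% of L. The computed flask held 6.21% of L, an excess of 57.9%.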